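The constants used here are made up; the run is a simulation.

The constants of this two-phase flask divide into those that bring reagent across, those that spend substrate and those that spend target.

    reagent in the reaction phase ⇌ reagent in the second phase, rate k1*([reagent in the reaction phase] - [reagent in the second phase]/K1) per volume of the first phase (K1 = 1.8, k1 = 0.054 h⁻¹)
    substrate + reagent in the reaction phase → target (k2 = 2.1 M⁻¹ h⁻¹)
    reagent in the reaction phase + target → over-reacted product (k3 = 2.1 M⁻¹ h⁻¹)
    substrate + target → side product (k4 = 0.42 M⁻¹ h⁻¹)
    2 substrate → homo dimer (k5 = 0.41 M⁻¹ h⁻¹)

substrate 0.050 M; reagent in the second phase 1.10 equiv; time 20 h; volume of the second phase over the first 2.0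

- percent here means substrate units held: one side product or homo dimer counts as two
- a doubled species enters its step squared and goes two at a time
- in the second phase: reagent in the second phase; everything else is in the first
- charges count per volume of the first phase; a concentration in a rate is the amount of a species over the volume of its own phase; every rate counts per litre of the first phase
- run time (flask): 20 h

- Saturday's: doubling the transfer coefficient of step 1, all else as stated
- Wednesday's: doubling the amount of reagent in the second phase, all else as stated

- the target standing at 20 h, as a percentage of the substrate charged
- the change that raises the amount of target at 20 h, in percent of the substrate charged most ("none" if none brings more than 2 percentage points) (Saturday's / Wednesday's / none)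
- amount of target at 20 h, in percent of the substrate charged, after Saturday's

Which must I know well? The target-spending constants I hold loosely for now. The side-product half-life of target, as charged, is 33 h, longer than the run. Over-reaction has the coupling constant, so it stays slower than coupling while target stands below substrate. The transfer coefficient and partition ratio enter the reagent supply. The dimerisation and coupling constants matter as a pair.

Twice the dimerisation constant over the coupling constant is 0.390. This is the break-even ratio: with less reagent per substrate than this in the reaction phase, dimerisation spends substrate faster than coupling.

Now the numbers. Reagent first crosses at 8.25 × 10⁻⁴ M h⁻¹. With substrate as charged, back-transfer and coupling remove it at 0.159 h⁻¹, so by this reckoning it levels near 0.00519 M. Against charged substrate that is 0.104, below break-even, so coupling runs at 0.266 of dimerisation. Dimerisation alone would spend 45.1% of the substrate. A lag factor of 0.686 for the climb gives me 8.21%, losses ignored. In this reckoning, doubling the reagent in the second phase doubles this to 16.4%. Doubling transfer gives 13.7%. I choose Wednesday's.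

The forecast gives 8.2%, Wednesday's and 11.7%, the last lower than mine for Saturday's. Of the losses it says: “Losses to over-reaction and side product are small but growing”.

The simulation gives 8.24%, Wednesday's with 6 percentage points against 3.4 points, and 11.7%. This flask is not at rest at 20.0 h. Its substrate and reagent readings put dimerisation at 1.75 times coupling. Read at 8.0 h, the same flask gives 3.80 by the break-even ratio. At 20.0 h target is still made 3.05 times faster than it is used up, and it stands at 12.6% at 40.0 h. At 200 h, substrate is down to 1.70%, over-reacted product stands at 22.6%, and target has fallen to 5.55%.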